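Once the feed has ended, every X charged stands as X, G or Q, so the share used up equals G plus Q, and you need only find where X stops and how the used part divides.

all flasks: X 0.22 M (fed, over 12 s)

| flask | E | D | remark | time |
|---|---|---|---|---|
| alpha | 0.22 M | 0.22 M | the very flask that is asked about, followed so far; the fed solution adds 0.25 times the starting volume |  |
| beta | 0.33 M | 0.22 M | run made earlier; the fed solution adds 0.25 times the starting volume |  |
| flask | 0.220 M | 0.220 M | the fed solution adds 0.25 times the starting volume | 10 min |

| run | time / min | X / % | G / % |
|---|---|---|---|
| alpha | 0.250 | 27.3 | 41.0 |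
| alpha | 0.833 | 5.8 | 41.3 |
| alpha | 1.33 | 5.1 | 40.1 |
| alpha | 2.00 | 5.4 | 40.3 |
| alpha | 3.00 | 5.7 | 43.3 |
| alpha | 4.00 | 4.7 | 41.8 |
| beta | 0.250 | 18.7 | 55.2 |
| beta | 0.833 | 1.3 | 62.2 |
| beta | 1.33 | 1.9 | 63.2 |
| beta | 2.00 | 0 | 62.5 |
| beta | 3.00 | 0 | 63.0 |
| beta | 4.00 | 0.7 | 61.3 |

(each reading ± 1 percentage point)

- share of the X used up at 10 min
- G at 10 min, in percent of the X charged
- Q at 10 min, in percent of the X charged

- every charge counts on the volume at the start, and the solution that is fed holds the whole dose
- what was read earlier has a scatter of 1 percentage point, one standard deviation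

The flask asked about is the alpha run followed further, and from 0.833 min to 4.00 min alpha's X averages 5.34% of its charge. If you take E as the limiting reagent, the X used up per E charged, both counted on the starting volume, reads 0.947; call this the spend ratio. Beta tests it, since there the ratio promises 1.42 of the X charge, more than the whole, and beta's X does read 0.7% at 4.00 min. For this flask I therefore reckon a conversion of 94.7%, and with alpha's late G averaging 41.4%, the balance leaves Q at 53.3%.

The weak link is the plateau itself, which might be a slow reaction rather than a stop. Between the first two alpha readings X falls, on average, at a pace of one halving per 0.261 min, so the span from 0.833 min to 4.00 min holds 12.1 such halvings, yet alpha's X reads just 1.1 percentage points lower there, with a scatter of 1 point on each reading. In the alpha readings the early pace has ended.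

The forecast, slightly different from my figures, gives 94.9% (93.5% to 97%), G 41.3% (39.8% to 43%) and Q 53.6% (51% to 56%), taking the flat X as a sign that “a partner has run out”.

The flask gives 94.2%, with G 41.5% and Q 52.7%.

    X + E → Q, rate k1*[X] as long as [E] is above zero (k = 0.0880 s⁻¹)
    E + D → L (k = 0.0290 M⁻¹ s⁻¹)
    X + E → G (k = 0.920 M⁻¹ s⁻¹)

At 10.0 min E in this flask stands at 0% of its charge. In a further flask, like this one but with 0.88 M of X, the spend ratio of 0.947 read from alpha gives 23.7%, and that flask converts 24.4%.

Readings and results are simulated with made-up constants.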